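The readings come from a simulation from invented constants, noise included.

Set ash beside maple: at 50.0 min they hold 28.2 % and 27.6 % starting material, and 5.8 % and 5.5 % target, although ash was charged at 0.31 M with 0.50 equiv other conformer and maple at 0.22 M with 0.75 equiv. So keep the charge of the new flasks near these and change the temperature.

| flask | starting material | other conformer | temperature | remark | time |
|---|---|---|---|---|---|
| ash | 0.31 M | 0.50 equiv | −5 °C | run made earlier |  |
| cedar | 0.48 M | 0.50 equiv | 20 °C | run made earlier |  |
| maple | 0.22 M | 0.75 equiv | −5 °C | run made earlier |  |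
| green | 0.22 M | 0.500 equiv | 0 °C |  | 80 min |
| ochre | 0.22 M | 0.500 equiv | 20 °C |  | 80 min |
| red | 0.22 M | 0.500 equiv | 40 °C |  | 80 min |

| run | time / min | target / % | starting material / % |
|---|---|---|---|
| ash | 4.00 | 0.4 | 55.4 |
| ash | 8.00 | 2.0 | 44.7 |
| ash | 15.0 | 2.7 | 34.8 |
| ash | 25.0 | 3.8 | 30.6 |
| ash | 50.0 | 5.8 | 28.2 |
| cedar | 1.33 | 4.2 | 20.0 |
| cedar | 4.00 | 7.6 | 11.5 |
| cedar | 8.00 | 11.1 | 9.8 |
| cedar | 12.0 | 13.0 | 9.6 |
| cedar | 20.0 | 19.5 | 8.1 |
| maple | 4.00 | 1.4 | 55.7 |
| maple | 8.00 | 1.8 | 44.2 |
| maple | 15.0 | 2.3 | 34.3 |
| maple | 25.0 | 3.8 | 29.6 |
| maple | 50.0 | 5.5 | 27.6 |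

(standard deviation of a reading: 0.5 percentage points)

- percent here means starting material units held: one side product counts as two
- candidate steps: starting material + target -> side product; starting material <-> dormant form; starting material <-> other conformer; target <-> isomer of the product; other conformer -> isomer of the product; starting material -> target
- in a conversion other conformer counts as not yet reacted

- the flask with the highest amount of target, in percent of the starting material and other conformer together charged ("all alike" if they lie within 1.5 percentage points) (green / ochre / red / all alike)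
- final target, as a percentage of the starting material and other conformer together charged, in green
- final target, as a percentage of the starting material and other conformer together charged, in ochre
- final target, as a percentage of the starting material and other conformer together charged, in red

Percentages alike at these two charges at −5 °C fit a target rate first order in one concentration, c(starting material). So read the target constant: the target gained per minute, divided by the mean starting material over the same late readings. Ash gives 0.00281 min⁻¹, and cedar gives 0.0759 min⁻¹, which is the target constant to carry at 20 °C.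

Now weigh the warming. At its last reading cedar's starting material lies lower than ash's at its last, 8.1 % against 28.2 %, but multiply each by its constant and cedar at that reading still makes target faster than ash, 0.00615 min⁻¹ against 7.93 × 10⁻⁴ min⁻¹. So go warm. My own estimate holds ochre at cedar's last starting material and gives 49.2 % target in 80 min, more than the forecast's figure for ochre. Cedar, at 20 °C, is the warmest run so far, so run red beside ochre and green.

The forecast names red, with 13 %, 33 % and 43 % for green, ochre and red, saying of red that “the pool is nearly consumed, so selectivity limits the yield”.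

The flasks give 13.0 %, 41.7 % and 24.2 % in green, ochre and red, so ochre leads.

starting material + target → side product (k = 1.10 × 10⁻⁴ L mol⁻¹ s⁻¹, Ea = 62.0 kJ mol⁻¹); starting material ⇌ dormant form (K = 2.60, k = 0.00340 s⁻¹, Ea = 70.0 kJ mol⁻¹, ΔH = 29.0 kJ mol⁻¹); starting material ⇌ other conformer (K = 0.330, k = 0.00750 s⁻¹, Ea = 75.0 kJ mol⁻¹, ΔH = 20.0 kJ mol⁻¹); target ⇌ isomer of the product (K = 8.00, k = 2.60 × 10⁻⁶ s⁻¹, Ea = 84.0 kJ mol⁻¹, ΔH = −11.0 kJ mol⁻¹); other conformer → isomer of the product (k = 7.00 × 10⁻⁵ s⁻¹, Ea = 96.0 kJ mol⁻¹); starting material → target (k = 1.10 × 10⁻⁴ s⁻¹, Ea = 85.0 kJ mol⁻¹); (constants at 0 °C) Ochre has not come to rest: from 40.0 min to 80.0 min the target constant predicts a gain of 14 percentage points against 12 points found, and at 800 min its target stands at 22.6 %. Green's own target constant, read the same way from its first 80.0 min, is 0.00630 min⁻¹; it reckons green at 24.9 % target at 180 min against 24.4 % simulated, and at 800 min green stands at 53.2 %. Red, holding 0 % starting material, still slips from 24.2 % to 18.5 %.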